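**Plan**

1. Ring locants used throughout: C1 (carries the exocyclic CH2), C2=C3, C4 (CMe2), C5, C6 (acyloxy stereocentre), C7, C8(CH3)=C9, C10, C11.
2. Retrosynthesis: cut the C6–O ester bond, replace C2=C3 by a C3 ketone (through the alcohol), then join C3 to C8 (Grob transform). This works because C3–C4(Me2)–C5–C6(O)–C7–C8(Me) is the substituted six-carbon unit of ketoisophorone: with C3–C8 bonded, the eleven-membered ring becomes that cyclohexane fused to a cycloheptane (C3, C2, C1, C11, C10, C9, C8), with oxygen on C3 and a leaving group on C9, 1,3 across C8.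
3. The bicycle is cut at C2–C3 (allyl metal + ketone) and C8–C9 (aldol). This leads back to ketoisophorone, 4-(chloromethyl)pent-4-enal (from tert-butyl acetate and 3-chloro-2-(chloromethyl)prop-1-ene) and isovanillic acid.
4. Forward: the six-membered ring is bought; C8–C9 is made by reductive aldol; the seven-membered ring by zinc Barbier closure of C2–C3; the eleven-membered ring by fragmentation of C3–C8; then C3 reduction, elimination to the diene, desilylation, acylation and phenol release.
5. Stereochemistry: C6 comes from asymmetric transfer hydrogenation and is not touched again. E-C8=C9 comes from antiperiplanar fragmentation of a C9 mesylate held cis to the C8 methyl. E-C2=C3 comes from E2 elimination beside quaternary C4. The C3, C8 and C9 stereocentres are sacrificial.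

Key step: step 10

Assumption: the aldol of step 5 is taken to place the new C8–C9 bond cis to the C6 silyloxy group (attack away from the pseudo-axial C4 methyl). C3, C8 and C9 all become sp2 in the key step, so the C8-epimeric series would pass through the same steps to the same eleven-membered ketone.

**Route**

Step 1
Reactants: 1 tert-butyl acetate; 2 3-chloro-2-(chloromethyl)prop-1-ene
Product: 4 tert-butyl 4-(chloromethyl)pent-4-enoate, via lithium ester enolate 3 (not isolated)
Conditions: LiN(i-Pr)2, THF, −78 °C; then 2 (3 equiv), −78 → 0 °C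
Reagents that add atoms: none
Why: Ester enolate alkylation, in which the lithium enolate displaces one allylic chloride of the symmetric dichloride (SN2 and SN2' lead to the same product) and the excess of 2 suppresses double alkylation.

Step 2
Reactants: 4 tert-butyl 4-(chloromethyl)pent-4-enoate
Product: 5 4-(chloromethyl)pent-4-enal
Conditions: i-Bu2AlH (1.1 equiv), CH2Cl2, −78 °C; aq. potassium sodium tartrate
Reagents that add atoms: none
Why: Partial ester reduction with i-Bu2AlH, which should stop at the aluminium hemiacetal of the bulky tert-butyl ester at −78 °C and release the aldehyde on hydrolysis, leaving the allylic chloride and the alkene untouched.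

Step 3
Reactants: 6 ketoisophorone (2,6,6-trimethylcyclohex-2-ene-1,4-dione)
Product: 7 (R)-4-hydroxy-2,6,6-trimethylcyclohex-2-en-1-one
Conditions: RuCl(p-cymene)[(R,R)-TsDPEN] (0.5 mol %), KOH (1 mol %), i-PrOH, 25 °C
Reagents that add atoms: none
Why: Noyori asymmetric transfer hydrogenation should reduce only the carbonyl flanked by CH2 and CH= (the other is shielded by the gem-dimethyl carbon and the methyl-bearing alkene carbon), and with the conjugated alkene in the role of the aryl group of an aryl ketone the (R,R) catalyst is expected to give the (R)-carbinol, the future C6.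

Step 4
Reactants: 7 (R)-4-hydroxy-2,6,6-trimethylcyclohex-2-en-1-one
Product: 8 (R)-4-[(tert-butyldimethylsilyl)oxy]-2,6,6-trimethylcyclohex-2-en-1-one
Conditions: TBSCl, imidazole, DMF, 25 °C
Reagents that add atoms: tert-butyldimethylsilyl chloride, CC(C)(C)[Si](C)(C)Cl
Why: Silylation of a secondary alcohol, giving a silyl ether that should tolerate the hydride, organozinc, oxidation, sulfonylation and base steps up to step 13.

Step 5
Reactants: 8 (R)-4-[(tert-butyldimethylsilyl)oxy]-2,6,6-trimethylcyclohex-2-en-1-one; 5 4-(chloromethyl)pent-4-enal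
Product: 10 (2S,4R)-4-[(tert-butyldimethylsilyl)oxy]-2-[4-(chloromethyl)-1-hydroxypent-4-en-1-yl]-2,6,6-trimethylcyclohexan-1-one (both carbinol epimers), via lithium enolate 9 (not isolated)
Conditions: LiBH(s-Bu)3, THF, −78 °C; then 5, −78 °C; AcOH, −78 °C
Reagents that add atoms: none
Why: Reductive aldol reaction, in which 1,4-hydride addition to the enone (its carbonyl blocked on both sides) gives the tetrasubstituted lithium enolate regiospecifically and this adds to the aldehyde to create quaternary C8, the aldehyde being expected on the face away from the pseudo-axial C4 methyl (cis to the equatorial C6 silyloxy group), while the C9 configuration is left open because steps 7 and 8 reset it.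

Step 6
Reactants: 10 aldol adduct (both C9 epimers)
Product: 12 cis-fused bicyclic diol with C3–OH and C8–CH3 cis to each other and trans to C6–OTBS (both C9 epimers), via allylzinc chloride 11 (not isolated)
Conditions: Zn dust, THF/sat. aq. NH4Cl (5:1), 25 °C
Reagents that add atoms: none
Why: Intramolecular Barbier allylation, in which zinc inserts into the allylic chloride and the allylzinc (both termini CH2, so no regiochemical issue) adds to the C3 ketone to close the seven-membered ring at C2–C3, axial attack on the chair cyclohexanone from the face opposite the axial C4 and C8 methyls with the tether equatorial setting C3 so that OH and the C8 methyl are cis.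

Step 7
Reactants: 12 bicyclic diol (both C9 epimers)
Product: 13 bicyclic β-hydroxy ketone (C9 ketone; C3–OH cis to C8–CH3)
Conditions: Dess–Martin periodinane, CH2Cl2, 0 → 25 °C
Reagents that add atoms: none
Why: Dess–Martin oxidation should convert the secondary C9 carbinol of both epimers into one ketone under near-neutral conditions that leave the tertiary C3 alcohol, the alkene and the silyl ether intact and give no base to trigger retro-aldol cleavage.

Step 8
Reactants: 13 bicyclic β-hydroxy ketone
Product: 14 bicyclic cis-1,3-diol (C3–OH, C8–CH3 and C9–OH on one face; C6–OTBS on the other)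
Conditions: Zn(BH4)2, Et2O, −20 °C
Reagents that add atoms: none
Why: Chelation-controlled hydride reduction of a β-hydroxy ketone, in which zinc bridges the C3 hydroxyl and the C9 carbonyl and hydride should add to the face remote from the angular C8 methyl and the bound oxygen, giving the 1,3-syn (here cis) diol with C9–OH cis to the C8 methyl.

Step 9
Reactants: 14 bicyclic cis-1,3-diol
Product: 15 bicyclic hydroxy mesylate (C3 tertiary OH free; C9–OMs cis to C8–CH3 and to C3–OH)
Conditions: MsCl, Et3N, CH2Cl2, −10 °C
Reagents that add atoms: methanesulfonyl chloride, CS(=O)(=O)Cl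
Why: Sulfonylation via sulfene should take place only at the secondary C9 hydroxyl, because the tertiary C3 hydroxyl sits between two quaternary carbons, and it leaves the C9 configuration unchanged.

Step 10
Reactants: 15 bicyclic hydroxy mesylate
Product: 17 (6S,8E)-6-[(tert-butyldimethylsilyl)oxy]-4,4,8-trimethyl-1-methylidenecycloundec-8-en-3-one, via potassium C3-alkoxide 16 (not isolated)
Conditions: KN(SiMe3)2 (1.0 equiv), THF, −78 → 0 °C; aq. NaH2PO4/Na2HPO4 buffer (pH 7), 0 °C
Reagents that add atoms: none
Why: Deprotonation of the tertiary C3 hydroxyl gives alkoxide 16, whose oxygen lone pair forms the C3=O bond as the C3–C8 σ bond breaks, the C8=C9 π bond forms and mesylate leaves C9 in one concerted antiperiplanar event, the closest known reaction type being the Grob fragmentation of cyclic 1,3-diol monosulfonates to medium-ring alkenones. No ring is closed by bond formation: the eleven-membered ring appears because the bond cleaved is the one shared by the six- and seven-membered rings, so no exo or endo mode applies. No stereocentre is created; C3, C8 and C9 become sp2 and only C6 remains. The step needs E geometry at C8=C9, and the substrate fixes it: with the mesylate cis to the angular methyl, the C9–O bond lies anti to C3–C8 only when C7 is anti to C10 and the methyl anti to the C9 hydrogen, which maps onto the E alkene. It also needs fragmentation to beat oxetane formation and plain elimination; the cis arrangement of the C3 oxygen and the C9 mesylate denies backside access to C9, and the aligned intramolecular push should outrun any intermolecular pathway. One equivalent of a base whose conjugate acid is inert, low temperature and a buffered quench should keep the β,γ-unsaturated ketone from moving into conjugation, and the crude ketone is carried on at once.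

Step 11
Reactants: 17 eleven-membered C3 ketone
Product: 18 (6S,8E)-6-[(tert-butyldimethylsilyl)oxy]-4,4,8-trimethyl-1-methylidenecycloundec-8-en-3-ol (both C3 epimers)
Conditions: NaBH4, CeCl3·7H2O, MeOH, −40 → 0 °C
Reagents that add atoms: none
Why: Luche reduction should reduce the ketone faster than it enolises, so the exocyclic alkene stays out of conjugation, and the C3 configuration does not matter because C3 becomes sp2 in step 12.

Step 12
Reactants: 18 eleven-membered C3 alcohol
Product: 20 (2E,6S,8E)-6-[(tert-butyldimethylsilyl)oxy]-4,4,8-trimethyl-1-methylidenecycloundeca-2,8-diene, via C3 mesylate 19 (not isolated)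
Conditions: MsCl, Et3N, CH2Cl2, 0 °C; then DBU, PhMe, 80 °C
Reagents that add atoms: none
Why: Mesylation followed by E2 elimination, in which quaternary C4 leaves the allylic C2 hydrogens as the only β-hydrogens and the antiperiplanar transition state that keeps C1 trans to the C4 quaternary carbon should give the conjugated E diene.

Step 13
Reactants: 20 silyl-protected trienyl ether
Product: 21 (2E,6S,8E)-4,4,8-trimethyl-1-methylidenecycloundeca-2,8-dien-6-ol
Conditions: Bu4NF, THF, 25 °C
Reagents that add atoms: none
Why: Fluoride cleavage of the secondary silyl ether (Si–F bond formation) should leave the diene, the trisubstituted alkene and the C6 configuration unchanged.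

Step 14
Reactants: 22 isovanillic acid (3-hydroxy-4-methoxybenzoic acid)
Product: 24 3-[(tert-butyldimethylsilyl)oxy]-4-methoxybenzoic acid, via bis-silylated acid 23 (not isolated)
Conditions: TBSCl (2.5 equiv), imidazole, DMF, 25 °C; then AcOH/THF/H2O, 25 °C
Reagents that add atoms: tert-butyldimethylsilyl chloride, CC(C)(C)[Si](C)(C)Cl
Why: Silylation of phenol and acid followed by selective hydrolysis of the labile silyl ester in aqueous acetic acid should leave the aryl silyl ether that masks the phenol during acylation.

Step 15
Reactants: 21 trienol; 24 3-[(tert-butyldimethylsilyl)oxy]-4-methoxybenzoic acid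
Product: 25 (2E,6S,8E)-4,4,8-trimethyl-1-methylidenecycloundeca-2,8-dien-6-yl 3-[(tert-butyldimethylsilyl)oxy]-4-methoxybenzoate
Conditions: DCC, DMAP (cat.), CH2Cl2, 25 °C
Reagents that add atoms: none
Why: Steglich esterification (carbodiimide activation, acyl transfer through DMAP) acylates the C6 hydroxyl with retention because the C6–O bond is not broken.

Step 16
Reactants: 25 silyl-protected ester
Product: 26 (2E,6S,8E)-4,4,8-trimethyl-1-methylidenecycloundeca-2,8-dien-6-yl 3-hydroxy-4-methoxybenzoate (CNP0220645.1)
Conditions: Bu4NF, AcOH, THF, 0 °C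
Reagents that add atoms: none
Why: Fluoride desilylation of an aryl silyl ether is fast at 0 °C, and the acetic acid buffer should keep the phenoxide from attacking the benzoate, so the ester, the diene and the stereocentre survive.

**Compound list** (C-locants in descriptive names are those of the plan)

1 | tert-butyl acetate | CC(=O)OC(C)(C)C | starting material
2 | 3-chloro-2-(chloromethyl)prop-1-ene | C=C(CCl)CCl | starting material
3 | lithium enolate of tert-butyl acetate | [Li]OC(=C)OC(C)(C)C | intermediate
4 | tert-butyl 4-(chloromethyl)pent-4-enoate | CC(C)(C)OC(=O)CCC(=C)CCl | intermediate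
5 | 4-(chloromethyl)pent-4-enal | O=CCCC(=C)CCl | intermediate
6 | ketoisophorone (2,6,6-trimethylcyclohex-2-ene-1,4-dione) | CC1=CC(=O)CC(C)(C)C1=O | starting material
7 | (R)-4-hydroxy-2,6,6-trimethylcyclohex-2-en-1-one | CC1=C[C@H](O)CC(C)(C)C1=O | intermediate
8 | (R)-4-[(tert-butyldimethylsilyl)oxy]-2,6,6-trimethylcyclohex-2-en-1-one | CC1=C[C@H](O[Si](C)(C)C(C)(C)C)CC(C)(C)C1=O | intermediate
9 | lithium (S)-4-[(tert-butyldimethylsilyl)oxy]-2,6,6-trimethylcyclohex-1-en-1-olate | [Li]OC1=C(C)C[C@H](O[Si](C)(C)C(C)(C)C)CC1(C)C | intermediate
10 | (2S,4R)-4-[(tert-butyldimethylsilyl)oxy]-2-[4-(chloromethyl)-1-hydroxypent-4-en-1-yl]-2,6,6-trimethylcyclohexan-1-one, both carbinol (C9) epimers; side chain cis to OTBS | O=C1C(C)(C)C[C@@H](O[Si](C)(C)C(C)(C)C)C[C@@]1(C)C(O)CCC(=C)CCl | intermediate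
11 | allylzinc chloride of 10 (CH2Cl replaced by CH2ZnCl) | O=C1C(C)(C)C[C@@H](O[Si](C)(C)C(C)(C)C)C[C@@]1(C)C(O)CCC(=C)C[Zn]Cl | intermediate
12 | cis-fused bicyclo[5.4.0]undecane diol: six-membered ring C3–C8, seven-membered ring C3, C2, C1(=CH2), C11, C10, C9, C8; C3–OH and C8–CH3 cis, both trans to C6–OTBS; C9–OH as both epimers | O[C@@]12CC(=C)CCC(O)[C@]1(C)C[C@H](O[Si](C)(C)C(C)(C)C)CC2(C)C | intermediate
13 | same bicycle with C9 ketone (β-hydroxy ketone; C3–OH cis to C8–CH3) | O[C@@]12CC(=C)CCC(=O)[C@]1(C)C[C@H](O[Si](C)(C)C(C)(C)C)CC2(C)C | intermediate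
14 | same bicycle, cis-1,3-diol: C3–OH, C8–CH3 and C9–OH on one face, C6–OTBS on the other | O[C@@]12CC(=C)CC[C@@H](O)[C@]1(C)C[C@H](O[Si](C)(C)C(C)(C)C)CC2(C)C | intermediate
15 | C9 monomesylate of 14: (1R,6R,7S,9R)-9-[(tert-butyldimethylsilyl)oxy]-1-hydroxy-7,11,11-trimethyl-3-methylidenebicyclo[5.4.0]undecan-6-yl methanesulfonate | O[C@@]12CC(=C)CC[C@@H](OS(C)(=O)=O)[C@]1(C)C[C@H](O[Si](C)(C)C(C)(C)C)CC2(C)C | intermediate
16 | potassium C3-alkoxide of 15 | [K]O[C@@]12CC(=C)CC[C@@H](OS(C)(=O)=O)[C@]1(C)C[C@H](O[Si](C)(C)C(C)(C)C)CC2(C)C | intermediate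
17 | (6S,8E)-6-[(tert-butyldimethylsilyl)oxy]-4,4,8-trimethyl-1-methylidenecycloundec-8-en-3-one | C=C1CC(=O)C(C)(C)C[C@@H](O[Si](C)(C)C(C)(C)C)C/C(C)=C/CC1 | intermediate
18 | (6S,8E)-6-[(tert-butyldimethylsilyl)oxy]-4,4,8-trimethyl-1-methylidenecycloundec-8-en-3-ol, both C3 epimers | C=C1CC(O)C(C)(C)C[C@@H](O[Si](C)(C)C(C)(C)C)C/C(C)=C/CC1 | intermediate
19 | C3 methanesulfonate of 18 | C=C1CC(OS(C)(=O)=O)C(C)(C)C[C@@H](O[Si](C)(C)C(C)(C)C)C/C(C)=C/CC1 | intermediate
20 | (2E,6S,8E)-6-[(tert-butyldimethylsilyl)oxy]-4,4,8-trimethyl-1-methylidenecycloundeca-2,8-diene | C=C1/C=C/C(C)(C)C[C@@H](O[Si](C)(C)C(C)(C)C)C/C(C)=C/CC1 | intermediate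
21 | (2E,6S,8E)-4,4,8-trimethyl-1-methylidenecycloundeca-2,8-dien-6-ol | C=C1/C=C/C(C)(C)C[C@@H](O)C/C(C)=C/CC1 | intermediate
22 | isovanillic acid | COc1ccc(C(=O)O)cc1O | starting material
23 | tert-butyldimethylsilyl 3-[(tert-butyldimethylsilyl)oxy]-4-methoxybenzoate | COc1ccc(C(=O)O[Si](C)(C)C(C)(C)C)cc1O[Si](C)(C)C(C)(C)C | intermediate
24 | 3-[(tert-butyldimethylsilyl)oxy]-4-methoxybenzoic acid | COc1ccc(C(=O)O)cc1O[Si](C)(C)C(C)(C)C | intermediate
25 | (2E,6S,8E)-4,4,8-trimethyl-1-methylidenecycloundeca-2,8-dien-6-yl 3-[(tert-butyldimethylsilyl)oxy]-4-methoxybenzoate | C=C1/C=C/C(C)(C)C[C@@H](OC(=O)c2ccc(OC)c(O[Si](C)(C)C(C)(C)C)c2)C/C(C)=C/CC1 | intermediate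
26 | (2E,6S,8E)-4,4,8-trimethyl-1-methylidenecycloundeca-2,8-dien-6-yl 3-hydroxy-4-methoxybenzoate (CNP0220645.1) | C=C1/C=C/C(C)(C)C[C@@H](OC(=O)c2ccc(OC)c(O)c2)C/C(C)=C/CC1 | target

**Step count and risks**

Total steps: 16. Longest linear sequence: 13 (steps 3–13, 15 and 16 from ketoisophorone; the branch from tert-butyl acetate through steps 1, 2 and 5 onward is equally long).

Steps most likely to fail:

Step 6. The allylzinc may be protonated or couple intermolecularly faster than it adds to the C3 carbonyl, which is flanked by two quaternary carbons, so the seven-membered ring would not close. The fallback replaces the organometallic closure by a Lewis-acid-promoted intramolecular Hosomi–Sakurai allylation and sets out from 1 and 8. Compound 1 is alkylated as in step 1 with commercial 2-(chloromethyl)-3-(trimethylsilyl)prop-1-ene to give tert-butyl 4-[(trimethylsilyl)methyl]pent-4-enoate F1. Reduction with i-Bu2AlH as in step 2 gives 4-[(trimethylsilyl)methyl]pent-4-enal F2. Reductive aldol of 8 with F2 as in step 5 gives the allylsilane aldol F3. TiCl4 in CH2Cl2 at −78 °C should then chelate the β-hydroxy ketone and let the allylsilane add to C3 with loss of the silyl group, coming back to the route at 12.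

Step 8. Facial selectivity of hydride addition at C9 may be poor in the flexible seven-membered ring, leaving part of the carbinol trans to the angular methyl; that epimer would fragment to the Z alkene or not at all. The fallback fixes C9 by reagent control before ring closure and sets out from 10. Dess–Martin oxidation gives the 1,3-diketone F4, which has no hydrogen between the carbonyls. Corey–Bakshi–Shibata reduction with (S)-2-methyl-CBS-oxazaborolidine and catecholborane should reduce only the side-chain ketone, since the ring ketone lies between two quaternary carbons, with quaternary C8 as the large group and the CH2 chain as the small one, to give the single (R)-carbinol F5. Zinc Barbier cyclisation as in step 6 then gives the cis diol directly, so the route is rejoined at 14 and steps 7 and 8 are not needed.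

Step 12. Ionisation of the neopentyl-type homoallylic mesylate (methyl shift, transannular participation of C8=C9) or formation of the Z diene may compete with the E2 elimination. The fallback works from the ketone oxidation level and sets out from 17. KN(SiMe3)2 and PhNTf2 in THF at −78 °C should give the dienyl triflate F6: enolisation is possible only toward C2, and the quaternary C4 forces C1 trans to C4 on the enolate. Reduction with Pd(OAc)2/PPh3, Bu3N and HCO2H in DMF then replaces the triflate by hydrogen with retention of alkene geometry and comes back to the route at 20; steps 11 and 12 are not needed.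

**Further compounds**

F1 | step 6 | tert-butyl 4-[(trimethylsilyl)methyl]pent-4-enoate | CC(C)(C)OC(=O)CCC(=C)C[Si](C)(C)C
F2 | step 6 | 4-[(trimethylsilyl)methyl]pent-4-enal | O=CCCC(=C)C[Si](C)(C)C
F3 | step 6 | (2S,4R)-4-[(tert-butyldimethylsilyl)oxy]-2-{1-hydroxy-4-[(trimethylsilyl)methyl]pent-4-en-1-yl}-2,6,6-trimethylcyclohexan-1-one, both carbinol epimers | O=C1C(C)(C)C[C@@H](O[Si](C)(C)C(C)(C)C)C[C@@]1(C)C(O)CCC(=C)C[Si](C)(C)C
F4 | step 8 | (2S,4R)-4-[(tert-butyldimethylsilyl)oxy]-2-[4-(chloromethyl)pent-4-enoyl]-2,6,6-trimethylcyclohexan-1-one | O=C1C(C)(C)C[C@@H](O[Si](C)(C)C(C)(C)C)C[C@@]1(C)C(=O)CCC(=C)CCl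
F5 | step 8 | (2S,4R)-4-[(tert-butyldimethylsilyl)oxy]-2-[(1R)-4-(chloromethyl)-1-hydroxypent-4-en-1-yl]-2,6,6-trimethylcyclohexan-1-one | O=C1C(C)(C)C[C@@H](O[Si](C)(C)C(C)(C)C)C[C@@]1(C)[C@H](O)CCC(=C)CCl
F6 | step 12 | (6S,8E)-6-[(tert-butyldimethylsilyl)oxy]-4,4,8-trimethyl-1-methylidenecycloundeca-2,8-dien-3-yl trifluoromethanesulfonate, ring carbons C1 and C4 trans across C2=C3 | C=C1/C=C(OS(=O)(=O)C(F)(F)F)/C(C)(C)C[C@@H](O[Si](C)(C)C(C)(C)C)C/C(C)=C/CC1
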